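**Retrosynthetic overview**
- The target (an α-hydroxy ketone) comes from oxidation of a secondary/tertiary 1,2-diol, itself from syn-dihydroxylation of the exocyclic alkene of cis-2-undecylidenecyclopent-4-ene-1,3-diyl diacetate, anti to both acetates.
- That diene comes from cis-selective 1,2-reduction of (E)-4-silyloxy-5-undecylidenecyclopent-2-enone, then silyl-to-acetyl exchange.
- The key C–C bond (ring carbon to side-chain carbon) comes from an intermolecular aldol of the α'-lithium enolate of 4-silyloxycyclopent-2-enone with undecanal, followed by dehydration.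
- The only ring, the cyclopentene, is made first by Piancatelli rearrangement of furfuryl alcohol; no other ring is formed.

Assumption: the SMILES has a mirror plane (acetoxy carbons R and S, carbinol carbon pseudo-asymmetric), so the target is an achiral meso compound. "Single enantiomer" is therefore read as "single diastereomer": both acetates cis to each other and to the undecanoyl group, tertiary OH trans. Racemic intermediates are used and their SMILES show one enantiomer.

**Step 1**
Reactants: 1 furfuryl alcohol (furan-2-ylmethanol)
Product: 2 rac-4-hydroxycyclopent-2-en-1-one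
Conditions: H2O, KH2PO4/H3PO4 (pH 4), reflux, 24–48 h; continuous EtOAc extraction
Reagents that add atoms: water O
Why: Piancatelli rearrangement, in which the furfuryl cation takes up water at C5, the ring opens to a hydroxypentadienyl cation and a conrotatory 4π electrocyclisation closes the cyclopentenone; the single stereocenter forms as the racemate, which is enough because the target is meso (the yield is modest but the material is very cheap).

**Step 2**
Reactants: 2 rac-4-hydroxycyclopent-2-en-1-one
Product: 3 rac-4-(tert-butyldimethylsilyloxy)cyclopent-2-en-1-one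
Conditions: TBSCl, Et3N, DMAP (cat.), CH2Cl2, 0 °C → rt
Reagents that add atoms: tert-butyldimethylsilyl chloride CC(C)(C)[Si](C)(C)Cl
Why: Standard silylation of a secondary alcohol under mild amine base, which avoids β-elimination of the hydroxy enone and gives an ether stable to LiN(iPr)2 and NaBH4; no stereocenter changes.

**Step 3**
Reactants: 3 rac-4-(tert-butyldimethylsilyloxy)cyclopent-2-en-1-one; 4 undecanal
Product: 6 rac-4-(tert-butyldimethylsilyloxy)-5-(1-hydroxyundecyl)cyclopent-2-en-1-one (4,5-trans; carbinol epimers), via lithium dienolate 5 (not isolated)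
Conditions: LiN(iPr)2 (1.1 equiv), THF, −78 °C, 3 added dropwise, 30 min; then 4 (1.2 equiv), −78 °C, 1 h; AcOH quench at −78 °C
Reagents that add atoms: none
Why: Intermolecular aldol addition, in which kinetic deprotonation at C5 gives the cross-conjugated lithium dienolate (it does not expel silanolate at −78 °C because that would give a cyclopentadienone) and this adds to the aldehyde anti to the OTBS group to form the key ring-to-chain C–C bond; the trans ring stereocenter and the carbinol stereocenter set here are both erased in step 4, so their ratio does not matter.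

**Step 4**
Reactants: 6 rac-4-(tert-butyldimethylsilyloxy)-5-(1-hydroxyundecyl)cyclopent-2-en-1-one
Product: 8 rac-(E)-4-(tert-butyldimethylsilyloxy)-5-undecylidenecyclopent-2-en-1-one, via mesylate 7 (not isolated)
Conditions: MsCl (1.5 equiv), Et3N (4 equiv), CH2Cl2, 0 °C → rt
Reagents that add atoms: none
Why: Mesylation followed by E1cB elimination of the β-mesyloxy ketone gives the cross-conjugated alkylidene enone, mainly the E isomer; the alkene geometry does not influence the configuration later set at the ring carbon, so any Z isomer converges.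

**Step 5**
Reactants: 8 rac-(E)-4-(tert-butyldimethylsilyloxy)-5-undecylidenecyclopent-2-en-1-one
Product: 9 rac-4-(tert-butyldimethylsilyloxy)-5-undecylidenecyclopent-2-en-1-ol (1,4-cis; decyl chain on the side of the silyloxy carbon)
Conditions: NaBH4, CeCl3·7H2O, MeOH, −78 → −40 °C
Reagents that add atoms: none
Why: Luche reduction gives clean 1,2-reduction of the dienone, and hydride is delivered to the face opposite the OTBS group across the flat ring, so the new carbinol stereocenter is cis to the silyloxy group (minor trans isomer removed by chromatography on Et3N-deactivated silica).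

**Step 6**
Reactants: 9 rac-4-(tert-butyldimethylsilyloxy)-5-undecylidenecyclopent-2-en-1-ol
Product: 10 rac-cis-2-undecylidenecyclopent-4-ene-1,3-diol
Conditions: Bu4NF (1.2 equiv), THF, 0 °C → rt
Reagents that add atoms: none
Why: Fluoride-mediated desilylation under non-acidic conditions, which the acid-labile bis-allylic alcohols tolerate; no stereocenter is touched.

**Step 7**
Reactants: 10 rac-cis-2-undecylidenecyclopent-4-ene-1,3-diol
Product: 11 rac-cis-2-undecylidenecyclopent-4-ene-1,3-diyl diacetate
Conditions: Ac2O, pyridine, DMAP (cat.), CH2Cl2, 0 °C → rt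
Reagents that add atoms: acetic anhydride CC(=O)OC(C)=O
Why: DMAP-catalysed acylation of both secondary alcohols under basic conditions with retention, installing the two acetates of the target before the oxidations.

**Step 8**
Reactants: 11 rac-cis-2-undecylidenecyclopent-4-ene-1,3-diyl diacetate
Product: 12 rac-2-hydroxy-2-(1-hydroxyundecyl)cyclopent-4-ene-1,3-diyl diacetate (tertiary OH trans to both acetates)
Conditions: OsO4 (2 mol%), N-methylmorpholine N-oxide (1.1 equiv), acetone/H2O 9:1, 0 °C, stopped when 11 is consumed; Na2SO3 quench
Reagents that add atoms: osmium tetroxide O=[Os](=O)(=O)=O (delivers both oxygens); N-methylmorpholine N-oxide C[N+]1([O-])CCOCC1 and water O (net oxygen sources that regenerate it)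
Why: Upjohn dihydroxylation, in which electrophilic OsO4 is expected to add faster to the more electron-rich trisubstituted exocyclic alkene than to the cis-disubstituted ring alkene, by concerted syn addition from the face opposite the two cis acetates; this places the tertiary OH trans to both acetates and the side-chain carbon cis to them, and the secondary carbinol configuration is irrelevant because it is oxidised next.

**Step 9**
Reactants: 12 rac-2-hydroxy-2-(1-hydroxyundecyl)cyclopent-4-ene-1,3-diyl diacetate
Product: 13 (1R,2r,3S)-2-hydroxy-2-undecanoylcyclopent-4-ene-1,3-diyl diacetate (meso target CNP0208983.3)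
Conditions: IBX (2-iodoxybenzoic acid, 1.5 equiv), DMSO, rt
Reagents that add atoms: none
Why: IBX oxidation converts the secondary alcohol of a 1,2-diol into the α-hydroxy ketone without glycol cleavage and cannot oxidise the tertiary alcohol; no stereocenter is formed, and the quaternary carbinol carbon has no α-hydrogen, so neither epimerisation nor β-elimination of acetate can occur.

**Compound list**
1 | furfuryl alcohol | OCc1ccco1 | starting material
2 | rac-4-hydroxycyclopent-2-en-1-one | O=C1C=C[C@@H](O)C1 | intermediate
3 | rac-4-(tert-butyldimethylsilyloxy)cyclopent-2-en-1-one | O=C1C=C[C@@H](O[Si](C)(C)C(C)(C)C)C1 | intermediate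
4 | undecanal | CCCCCCCCCCC=O | starting material
5 | lithium 3-(tert-butyldimethylsilyloxy)cyclopenta-1,4-dien-1-olate (α'-dienolate of 3, not isolated) | [Li+].[O-]C1=C[C@H](O[Si](C)(C)C(C)(C)C)C=C1 | intermediate
6 | rac-4-(tert-butyldimethylsilyloxy)-5-(1-hydroxyundecyl)cyclopent-2-en-1-one, 4,5-trans, carbinol epimers | CCCCCCCCCCC(O)[C@@H]1C(=O)C=C[C@H]1O[Si](C)(C)C(C)(C)C | intermediate
7 | methanesulfonate of 6 (not isolated) | CCCCCCCCCCC(OS(C)(=O)=O)[C@@H]1C(=O)C=C[C@H]1O[Si](C)(C)C(C)(C)C | intermediate
8 | rac-(E)-4-(tert-butyldimethylsilyloxy)-5-undecylidenecyclopent-2-en-1-one | CCCCCCCCCC/C=C1/C(=O)C=C[C@H]1O[Si](C)(C)C(C)(C)C | intermediate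
9 | rac-4-(tert-butyldimethylsilyloxy)-5-undecylidenecyclopent-2-en-1-ol, 1,4-cis | CCCCCCCCCC/C=C1/[C@@H](O)C=C[C@H]1O[Si](C)(C)C(C)(C)C | intermediate
10 | rac-cis-2-undecylidenecyclopent-4-ene-1,3-diol | CCCCCCCCCC/C=C1/[C@@H](O)C=C[C@H]1O | intermediate
11 | rac-cis-2-undecylidenecyclopent-4-ene-1,3-diyl diacetate | CCCCCCCCCC/C=C1/[C@@H](OC(C)=O)C=C[C@H]1OC(C)=O | intermediate
12 | rac-2-hydroxy-2-(1-hydroxyundecyl)cyclopent-4-ene-1,3-diyl diacetate, acetates cis to each other and to the side chain | CCCCCCCCCC[C@H](O)[C@@]1(O)[C@@H](OC(C)=O)C=C[C@H]1OC(C)=O | intermediate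
13 | (1R,2r,3S)-2-hydroxy-2-undecanoylcyclopent-4-ene-1,3-diyl diacetate (meso) | CCCCCCCCCCC(=O)[C@@]1(O)[C@@H](OC(C)=O)C=C[C@H]1OC(C)=O | target

**Step count and risks**
Total steps: 9. Longest linear sequence: 9 steps (1 → 13); undecanal 4 is used as bought.

The three steps most likely to fail:

Step 8 (chemoselectivity). Both alkenes of 11 carry the same two allylic acetates, so the preference for the exocyclic alkene rests only on its extra alkyl substituent, and over-oxidation of the ring alkene can erode the yield. The fallback sets out from dienone 8 and comes back at diol 12. The exocyclic alkene is dihydroxylated at the dienone stage (OsO4 cat., N-methylmorpholine N-oxide, acetone/H2O, attack anti to OTBS), where the competing ring alkene is the cis-disubstituted double bond of a cyclopentenone and any tetraol is removed early. This gives rac-4-(tert-butyldimethylsilyloxy)-5-hydroxy-5-(1-hydroxyundecyl)cyclopent-2-en-1-one F3. The diol is tied up with 2-methoxypropene and PPTS in CH2Cl2 as the acetonide rac-9-(tert-butyldimethylsilyloxy)-4-decyl-2,2-dimethyl-1,3-dioxaspiro[4.4]non-7-en-6-one F4. Luche reduction (NaBH4, CeCl3·7H2O, MeOH, −78 °C), with hydride anti to both the OTBS group and the CH(decyl) arm of the dioxolane, gives the cis alcohol rac-9-(tert-butyldimethylsilyloxy)-4-decyl-2,2-dimethyl-1,3-dioxaspiro[4.4]non-7-en-6-ol F5. Bu4NF in THF gives rac-4-decyl-2,2-dimethyl-1,3-dioxaspiro[4.4]non-7-ene-6,9-diol F6, and Ac2O, pyridine and DMAP give rac-4-decyl-2,2-dimethyl-1,3-dioxaspiro[4.4]non-7-ene-6,9-diyl diacetate F7. Hydrolysis of the acetonide with 80% aqueous AcOH at 40 °C delivers 12, which is oxidised as in step 9. This order also avoids all bis-allylic intermediates.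

Step 3 (aldol). The dienolate 5 can undergo Michael self-addition or lose silanolate, and the aldolate can revert. The fallback sets out from undecanal 4 and comes back at diol 10, replacing steps 3 to 6. Undecanal is condensed with freshly cracked cyclopentadiene (pyrrolidine, MeOH, 0 °C → rt, an aldol-type condensation through the iminium ion) to give 6-decylfulvene F1. This is photo-oxygenated (O2, hν, tetraphenylporphyrin, CH2Cl2/MeOH, −40 °C) in the presence of thiourea, so that the [4+2] adduct rac-7-undecylidene-2,3-dioxabicyclo[2.2.1]hept-5-ene F2 is reduced as it forms. The product is diol 10, whose cis relationship is fixed by the peroxide bridge; the route continues with step 7.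

Step 9 (oxidation next to a tertiary alcohol). Diol 12 can suffer 1,3-acetyl migration to the side-chain hydroxyl before oxidation, and the α-ketol can rearrange or cleave under harsher oxidants. The fallback sets out from diene 11 and comes back at target 13 without ever freeing the diol. It is a one-step ketohydroxylation with RuCl3 (1 mol%), KHSO5 (as 2KHSO5·KHSO4·K2SO4) and NaHCO3 in EtOAc/MeCN/H2O at rt for a few minutes; the ruthenate ester formed anti to the acetates is oxidised in place to the tertiary alcohol and ketone. It makes no compound outside the list (none F0).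

**Further compounds**
F1 | step 3 | 6-decylfulvene (5-undecylidenecyclopenta-1,3-diene) | CCCCCCCCCCC=C1C=CC=C1
F2 | step 3 | rac-7-undecylidene-2,3-dioxabicyclo[2.2.1]hept-5-ene | CCCCCCCCCC/C=C1/[C@@H]2C=C[C@H]1OO2
F3 | step 8 | rac-4-(tert-butyldimethylsilyloxy)-5-hydroxy-5-(1-hydroxyundecyl)cyclopent-2-en-1-one, tertiary OH trans to OTBS | CCCCCCCCCC[C@H](O)[C@@]1(O)C(=O)C=C[C@H]1O[Si](C)(C)C(C)(C)C
F4 | step 8 | rac-9-(tert-butyldimethylsilyloxy)-4-decyl-2,2-dimethyl-1,3-dioxaspiro[4.4]non-7-en-6-one | CCCCCCCCCC[C@@H]1OC(C)(C)O[C@@]12C(=O)C=C[C@H]2O[Si](C)(C)C(C)(C)C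
F5 | step 8 | rac-9-(tert-butyldimethylsilyloxy)-4-decyl-2,2-dimethyl-1,3-dioxaspiro[4.4]non-7-en-6-ol, 6,9-cis | CCCCCCCCCC[C@@H]1OC(C)(C)O[C@@]12[C@@H](O)C=C[C@H]2O[Si](C)(C)C(C)(C)C
F6 | step 8 | rac-4-decyl-2,2-dimethyl-1,3-dioxaspiro[4.4]non-7-ene-6,9-diol, 6,9-cis | CCCCCCCCCC[C@@H]1OC(C)(C)O[C@@]12[C@@H](O)C=C[C@H]2O
F7 | step 8 | rac-4-decyl-2,2-dimethyl-1,3-dioxaspiro[4.4]non-7-ene-6,9-diyl diacetate, 6,9-cis | CCCCCCCCCC[C@@H]1OC(C)(C)O[C@@]12[C@@H](OC(C)=O)C=C[C@H]2OC(C)=O
F0 | step 9 | none | none
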